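The route rests on cutting the aryl–oxygen bond O1–C8a of the 1,4-benzodioxane (O1, C2 aryl, C3 methyl, O4, C4a, C5 methoxy, C7 propenyl, C8a). Because the dioxane ring holds two aryl–oxygen bonds, this one can be made last from an open chain without touching a stereocentre. The precursor is a threo (1R,2R) 2-aryloxy-1-arylpropan-1-ol with bromine at the future C8a, the C7 aldehyde masked as a dioxolane and the phenol as a TIPS ether. One palladium-catalysed intramolecular etherification closes the dioxane ring and carries C2 and C3, set beforehand from (S)-lactate and by Felkin–Anh reduction, into the trans ring unchanged.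

Key step: step 7

Assumption: the target descriptors (2R,3R) correspond to the trans-2-aryl-3-methyl ring with an (E)-propenyl group; 1,1-diiodoethane and rac-2-(di-tert-butylphosphino)-1,1'-binaphthyl are taken as purchasable reagents.

Step 1
Reactants: 1 5-bromovanillin; 2 ethyl (S)-lactate
Product: 3 ethyl (2R)-2-(2-bromo-4-formyl-6-methoxyphenoxy)propanoate
Conditions: PPh3, DIAD, THF, 0 °C → rt
Reagents that add atoms: none
Why: Mitsunobu etherification, in which the acidic phenol 1 displaces the alkoxyphosphonium of the lactate by SN2, so the (S) centre should invert cleanly to the (R)-aryloxypropanoate that later becomes C3.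

Step 2
Reactants: 3 ethyl (2R)-2-(2-bromo-4-formyl-6-methoxyphenoxy)propanoate
Product: 4 ethyl (2R)-2-[2-bromo-4-(1,3-dioxolan-2-yl)-6-methoxyphenoxy]propanoate
Conditions: Me3SiOCH2CH2OSiMe3, Me3SiOTf (cat.), CH2Cl2, −78 → −20 °C; pyridine quench
Reagents that add atoms: 1,2-bis(trimethylsilyloxy)ethane, C[Si](C)(C)OCCO[Si](C)(C)C
Why: Noyori acetalisation masks the aldehyde under aprotic, non-basic conditions that should leave the ester and the enolisable alpha-aryloxy stereocentre untouched.

Step 3
Reactants: 4 ethyl (2R)-2-[2-bromo-4-(1,3-dioxolan-2-yl)-6-methoxyphenoxy]propanoate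
Product: 5 (2R)-2-[2-bromo-4-(1,3-dioxolan-2-yl)-6-methoxyphenoxy]-N-methoxy-N-methylpropanamide
Conditions: MeNHOMe·HCl, i-PrMgCl, THF, −20 °C; sat. aq. NH4Cl
Reagents that add atoms: N,O-dimethylhydroxylamine hydrochloride, Cl.CNOC
Why: Weinreb amide formation by ester aminolysis with the chloromagnesium amide made in the flask, a weakly basic nucleophile that should neither epimerise the alpha centre nor exchange the electron-rich aryl bromide at this temperature.

Step 4
Reactants: 6 4-bromo-2,6-dimethoxyphenol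
Product: 7 (4-bromo-2,6-dimethoxyphenoxy)triisopropylsilane
Conditions: TIPSCl, imidazole, DMF, rt
Reagents that add atoms: triisopropylsilyl chloride, CC(C)[Si](Cl)(C(C)C)C(C)C
Why: Standard phenol silylation; the TIPS ether, shielded by two ortho methoxy groups, should survive Grignard formation, hydride, hot Cs2CO3 and dilute acid, and is removable by fluoride without touching an alkene.

Step 5
Reactants: 5 (2R)-2-[2-bromo-4-(1,3-dioxolan-2-yl)-6-methoxyphenoxy]-N-methoxy-N-methylpropanamide; 7 (4-bromo-2,6-dimethoxyphenoxy)triisopropylsilane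
Product: 10 (2R)-2-[2-bromo-4-(1,3-dioxolan-2-yl)-6-methoxyphenoxy]-1-[3,5-dimethoxy-4-(triisopropylsilyloxy)phenyl]propan-1-one, via arylmagnesium bromide 8 (not isolated), via magnesium hemiaminal chelate 9 (not isolated)
Conditions: 7, Mg turnings (I2 crystal), THF, reflux; then 5, THF, −20 → 0 °C; cold sat. aq. NH4Cl
Reagents that add atoms: none
Why: Weinreb ketone synthesis, in which the chelated tetrahedral adduct 9 persists until the quench, so a second addition is blocked and the alpha-aryloxy ketone is never exposed to the basic Grignard reagent, which should preserve the (R) centre.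

Step 6
Reactants: 10 (2R)-2-[2-bromo-4-(1,3-dioxolan-2-yl)-6-methoxyphenoxy]-1-[3,5-dimethoxy-4-(triisopropylsilyloxy)phenyl]propan-1-one
Product: 11 (1R,2R)-2-[2-bromo-4-(1,3-dioxolan-2-yl)-6-methoxyphenoxy]-1-[3,5-dimethoxy-4-(triisopropylsilyloxy)phenyl]propan-1-ol
Conditions: K[HB(s-Bu)3], THF, −78 °C; sat. aq. NH4Cl
Reagents that add atoms: none
Why: Felkin–Anh (polar) reduction with a bulky hydride whose potassium counter-ion chelates poorly in THF, so hydride should add anti to the C–OAr bond and past the small alpha hydrogen, setting the new carbinol centre as (1R) and giving the threo alcohol (chelation would give erythro).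

Step 7
Reactants: 11 (1R,2R)-2-[2-bromo-4-(1,3-dioxolan-2-yl)-6-methoxyphenoxy]-1-[3,5-dimethoxy-4-(triisopropylsilyloxy)phenyl]propan-1-ol
Product: 12 (2R,3R)-7-(1,3-dioxolan-2-yl)-2-[3,5-dimethoxy-4-(triisopropylsilyloxy)phenyl]-5-methoxy-3-methyl-2,3-dihydro-1,4-benzodioxine
Conditions: Pd(OAc)2 (5 mol %), rac-2-(di-tert-butylphosphino)-1,1'-binaphthyl (6 mol %), Cs2CO3, toluene (0.05 M), 80 °C
Reagents that add atoms: none
Why: The divalent palladium salt is reduced in situ to zerovalent palladium, which inserts into the C8a–Br bond; Cs2CO3 then turns the C2 hydroxyl into a palladium-bound alkoxide, and C–O reductive elimination from the seven-membered aryl(alkoxo)palladium chelate forms O1–C8a. The closest known reaction type is the palladium-catalysed intramolecular etherification of aryl halides with alcohols (Buchwald–Hartwig C–O coupling), established for secondary alcohols and for 1,4-benzodioxanes. The dioxane ring closes in a 6-exo mode, O1 bonding to the sp2 carbon C8a with the C–Br bond outside the new ring. No stereocentre is created and no bond to C2 or C3 is broken, so the threo (1R,2R) alcohol should pass with retention into the trans (2R,3R) ring. The selectivity needed is chemoselectivity, reductive elimination against beta-hydride elimination of the benzylic alkoxide; the bulky electron-rich phosphine and the favourable ring size should secure it, while the bromine position inherited from 1 fixes the regiochemistry.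

Step 8
Reactants: 12 (2R,3R)-7-(1,3-dioxolan-2-yl)-2-[3,5-dimethoxy-4-(triisopropylsilyloxy)phenyl]-5-methoxy-3-methyl-2,3-dihydro-1,4-benzodioxine
Product: 13 (2R,3R)-3-[3,5-dimethoxy-4-(triisopropylsilyloxy)phenyl]-8-methoxy-2-methyl-2,3-dihydro-1,4-benzodioxine-6-carbaldehyde
Conditions: 1 M aq. HCl, THF, rt
Reagents that add atoms: water, O
Why: Acid-catalysed acetal hydrolysis; the hindered aryl TIPS ether and the aryl ether bonds of the dioxane ring should be stable to dilute acid at room temperature, so only the dioxolane is lost.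

Step 9
Reactants: 13 (2R,3R)-3-[3,5-dimethoxy-4-(triisopropylsilyloxy)phenyl]-8-methoxy-2-methyl-2,3-dihydro-1,4-benzodioxine-6-carbaldehyde
Product: 14 (2R,3R)-2-[3,5-dimethoxy-4-(triisopropylsilyloxy)phenyl]-5-methoxy-3-methyl-7-[(1E)-prop-1-en-1-yl]-2,3-dihydro-1,4-benzodioxine
Conditions: CrCl2 (divalent chromium), CH3CHI2, THF, 0 °C → rt
Reagents that add atoms: 1,1-diiodoethane, CC(I)I
Why: Takai–Utimoto ethylidenation, in which the gem-dichromium reagent adds to the aldehyde and eliminates with a preference for the (E)-alkene under non-basic conditions that the silyl ether and both stereocentres should tolerate.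

Step 10
Reactants: 14 (2R,3R)-2-[3,5-dimethoxy-4-(triisopropylsilyloxy)phenyl]-5-methoxy-3-methyl-7-[(1E)-prop-1-en-1-yl]-2,3-dihydro-1,4-benzodioxine
Product: 15 2,6-dimethoxy-4-[(2R,3R)-5-methoxy-3-methyl-7-[(1E)-prop-1-en-1-yl]-2,3-dihydro-1,4-benzodioxin-2-yl]phenol
Conditions: Bu4NF, AcOH, THF, 0 °C
Reagents that add atoms: none
Why: Fluoride-induced desilylation of the aryl silyl ether, buffered with acetic acid so that the oxidation-prone electron-rich phenoxide is protonated at once and the propenyl group and dioxane ring stay untouched.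

Compound list
1 | 5-bromovanillin | COc1cc(C=O)cc(Br)c1O | starting material
2 | ethyl (S)-lactate | CCOC(=O)[C@H](C)O | starting material
3 | ethyl (2R)-2-(2-bromo-4-formyl-6-methoxyphenoxy)propanoate | CCOC(=O)[C@@H](C)Oc1c(Br)cc(C=O)cc1OC | intermediate
4 | ethyl (2R)-2-[2-bromo-4-(1,3-dioxolan-2-yl)-6-methoxyphenoxy]propanoate | CCOC(=O)[C@@H](C)Oc1c(Br)cc(C2OCCO2)cc1OC | intermediate
5 | (2R)-2-[2-bromo-4-(1,3-dioxolan-2-yl)-6-methoxyphenoxy]-N-methoxy-N-methylpropanamide | CON(C)C(=O)[C@@H](C)Oc1c(Br)cc(C2OCCO2)cc1OC | intermediate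
6 | 4-bromo-2,6-dimethoxyphenol | COc1cc(Br)cc(OC)c1O | starting material
7 | (4-bromo-2,6-dimethoxyphenoxy)triisopropylsilane | COc1cc(Br)cc(OC)c1O[Si](C(C)C)(C(C)C)C(C)C | intermediate
8 | [3,5-dimethoxy-4-(triisopropylsilyloxy)phenyl]magnesium bromide | COc1cc([Mg]Br)cc(OC)c1O[Si](C(C)C)(C(C)C)C(C)C | intermediate
9 | bromomagnesium alkoxide of the tetrahedral N-methoxy-N-methyl hemiaminal formed from 8 and 5 (2R; new carbon unassigned) | CON(C)C(O[Mg]Br)(c1cc(OC)c(O[Si](C(C)C)(C(C)C)C(C)C)c(OC)c1)[C@@H](C)Oc1c(Br)cc(C2OCCO2)cc1OC | intermediate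
10 | (2R)-2-[2-bromo-4-(1,3-dioxolan-2-yl)-6-methoxyphenoxy]-1-[3,5-dimethoxy-4-(triisopropylsilyloxy)phenyl]propan-1-one | O=C(c1cc(OC)c(O[Si](C(C)C)(C(C)C)C(C)C)c(OC)c1)[C@@H](C)Oc1c(Br)cc(C2OCCO2)cc1OC | intermediate
11 | (1R,2R)-2-[2-bromo-4-(1,3-dioxolan-2-yl)-6-methoxyphenoxy]-1-[3,5-dimethoxy-4-(triisopropylsilyloxy)phenyl]propan-1-ol | Brc1cc(C2OCCO2)cc(OC)c1O[C@H](C)[C@H](O)c1cc(OC)c(O[Si](C(C)C)(C(C)C)C(C)C)c(OC)c1 | intermediate
12 | (2R,3R)-7-(1,3-dioxolan-2-yl)-2-[3,5-dimethoxy-4-(triisopropylsilyloxy)phenyl]-5-methoxy-3-methyl-2,3-dihydro-1,4-benzodioxine | O1CCOC1c1cc(OC)c2c(c1)O[C@H](c1cc(OC)c(O[Si](C(C)C)(C(C)C)C(C)C)c(OC)c1)[C@@H](C)O2 | intermediate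
13 | (2R,3R)-3-[3,5-dimethoxy-4-(triisopropylsilyloxy)phenyl]-8-methoxy-2-methyl-2,3-dihydro-1,4-benzodioxine-6-carbaldehyde | O=Cc1cc(OC)c2c(c1)O[C@H](c1cc(OC)c(O[Si](C(C)C)(C(C)C)C(C)C)c(OC)c1)[C@@H](C)O2 | intermediate
14 | (2R,3R)-2-[3,5-dimethoxy-4-(triisopropylsilyloxy)phenyl]-5-methoxy-3-methyl-7-[(1E)-prop-1-en-1-yl]-2,3-dihydro-1,4-benzodioxine | C/C=C/c1cc(OC)c2c(c1)O[C@H](c1cc(OC)c(O[Si](C(C)C)(C(C)C)C(C)C)c(OC)c1)[C@@H](C)O2 | intermediate
15 | 2,6-dimethoxy-4-[(2R,3R)-5-methoxy-3-methyl-7-[(1E)-prop-1-en-1-yl]-2,3-dihydro-1,4-benzodioxin-2-yl]phenol | C/C=C/c1cc(OC)c2c(c1)O[C@H](c1cc(OC)c(O)c(OC)c1)[C@@H](C)O2 | target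

Total step count: 10. Longest linear sequence: 9 steps (steps 1, 2, 3, 5, 6, 7, 8, 9, 10 from 5-bromovanillin); step 4 prepares the second aryl fragment.

Steps most likely to fail

Step 7. The process at risk is beta-hydride elimination from the palladium alkoxide, or slow oxidative addition into the electron-rich ortho-alkoxy aryl bromide, taking over from C–O reductive elimination. The fallback sets out from 11 and comes back at 13; it puts the ring oxygen on the arene first and makes the benzylic C–O bond instead.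
- Miyaura borylation of 11 (PdCl2(dppf), B2pin2, KOAc, dioxane, 80 °C; the weak base forms no alkoxide) should give (1R,2R)-2-[4-(1,3-dioxolan-2-yl)-2-methoxy-6-(4,4,5,5-tetramethyl-1,3,2-dioxaborolan-2-yl)phenoxy]-1-[3,5-dimethoxy-4-(triisopropylsilyloxy)phenyl]propan-1-ol F1.
- Oxidation with NaBO3·4H2O in THF/H2O should give the phenol (1R,2R)-2-[4-(1,3-dioxolan-2-yl)-2-hydroxy-6-methoxyphenoxy]-1-[3,5-dimethoxy-4-(triisopropylsilyloxy)phenyl]propan-1-ol F2.
- CF3CO2H in wet CH2Cl2 at 0 °C should ionise the electron-rich benzylic alcohol; the phenol traps the cation to close the dioxane ring in the thermodynamically preferred trans arrangement (C3 untouched, C2 set by the equatorial preference of the aryl group). The dioxolane is hydrolysed in the same operation, so the sequence rejoins the route at aldehyde 13.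

Step 6. The process at risk is poor facial selectivity, with chelation-controlled hydride delivery competing and eroding the threo preference. The fallback sets out from 10 and comes back at 11; it uses full chelation control and then inverts the carbinol.
- Zn(BH4)2 in Et2O at −20 °C should reduce through the five-membered zinc chelate to the erythro alcohol (1S,2R)-2-[2-bromo-4-(1,3-dioxolan-2-yl)-6-methoxyphenoxy]-1-[3,5-dimethoxy-4-(triisopropylsilyloxy)phenyl]propan-1-ol F3.
- Mitsunobu inversion with 4-nitrobenzoic acid, PPh3 and DIAD in THF should give (1R,2R)-2-[2-bromo-4-(1,3-dioxolan-2-yl)-6-methoxyphenoxy]-1-[3,5-dimethoxy-4-(triisopropylsilyloxy)phenyl]propyl 4-nitrobenzoate F4.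
- Brief methanolysis with K2CO3 in MeOH at 0 °C should release 11.

Step 9. The process at risk is incomplete (E)-selectivity or sluggish formation of the gem-dichromium reagent. The fallback sets out from 13 and comes back at 14: Julia–Kocienski olefination with 5-(ethylsulfonyl)-1-phenyl-1H-tetrazole and KN(SiMe3)2 in DME, −60 °C → rt, a reaction type that favours (E)-alkenes with electron-rich aromatic aldehydes. No new compound is made on this way (F0).

Further compounds
F1 | step 7 | (1R,2R)-2-[4-(1,3-dioxolan-2-yl)-2-methoxy-6-(4,4,5,5-tetramethyl-1,3,2-dioxaborolan-2-yl)phenoxy]-1-[3,5-dimethoxy-4-(triisopropylsilyloxy)phenyl]propan-1-ol | CC1(C)OB(OC1(C)C)c1cc(C2OCCO2)cc(OC)c1O[C@H](C)[C@H](O)c1cc(OC)c(O[Si](C(C)C)(C(C)C)C(C)C)c(OC)c1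
F2 | step 7 | (1R,2R)-2-[4-(1,3-dioxolan-2-yl)-2-hydroxy-6-methoxyphenoxy]-1-[3,5-dimethoxy-4-(triisopropylsilyloxy)phenyl]propan-1-ol | Oc1cc(C2OCCO2)cc(OC)c1O[C@H](C)[C@H](O)c1cc(OC)c(O[Si](C(C)C)(C(C)C)C(C)C)c(OC)c1
F3 | step 6 | (1S,2R)-2-[2-bromo-4-(1,3-dioxolan-2-yl)-6-methoxyphenoxy]-1-[3,5-dimethoxy-4-(triisopropylsilyloxy)phenyl]propan-1-ol | Brc1cc(C2OCCO2)cc(OC)c1O[C@H](C)[C@@H](O)c1cc(OC)c(O[Si](C(C)C)(C(C)C)C(C)C)c(OC)c1
F4 | step 6 | (1R,2R)-2-[2-bromo-4-(1,3-dioxolan-2-yl)-6-methoxyphenoxy]-1-[3,5-dimethoxy-4-(triisopropylsilyloxy)phenyl]propyl 4-nitrobenzoate | Brc1cc(C2OCCO2)cc(OC)c1O[C@H](C)[C@H](OC(=O)c1ccc(cc1)[N+](=O)[O-])c1cc(OC)c(O[Si](C(C)C)(C(C)C)C(C)C)c(OC)c1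
F0 | step 9 | none | none
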